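Retrosynthesis cuts O1–C8a (the aryl ether bond of ring C), C3–C4 (aldol), the aryl–CH2 bond of the ring B side chain (Negishi) and the C8–CH2 bond of the prenyl group; the C4 ketone is carried as a silyl ether and the 5,7-phenols as MOM ethers.
Enabling feature: O1 sits on C8a of ring A, between C8 (prenyl) and C4a, with the C5 and C7 oxygens meta to it, so this phenolic carbon can carry a triflate and ring C can be closed by aryl–O bond formation from the C2 hydroxyl; the C2–O bond, benzylic and para to the 4'-methoxy group of ring B, is never broken.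
Forward: the ring A aldehyde (C-prenylation, bis-MOM protection, triflation) and the ring B methyl ketone (Negishi coupling) are made separately and joined by aldol at C3–C4; the C4 hydroxyl is silylated, the C2 ketone reduced, ring C closed by palladium etherification, then desilylation, oxidation and MOM removal follow.
Stereochemistry: the only stereocentre, C2 (S), comes from a Corey–Bakshi–Shibata reduction with the (R)-oxazaborolidine (reagent control) and is retained in the ring closure; C4 is carried as an epimer mixture and ends as the ketone.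

Key step: step 8

Remark: the C4 carbinol centre of compounds 11 to 15 is formed without control and carried as a mixture of both configurations, because step 10 converts it into the carbonyl group.

Step 1
Reactants: 1 2,4,6-trihydroxybenzaldehyde; 2 prenyl bromide (1-bromo-3-methylbut-2-ene)
Product: 3 2,4,6-trihydroxy-3-(3-methylbut-2-en-1-yl)benzaldehyde
Conditions: 2 (0.9 equiv), DBU (1.0 equiv), THF, 0 °C → rt
Reagents that add atoms: none
Why: Base-mediated C-alkylation of the acylphloroglucinol-type phenoxide with prenyl bromide at one of the two equivalent free ring carbons is a well-used entry to mono-C-prenyl phloroglucinols, and a slight deficit of bromide should limit double and O-alkylation.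

Step 2
Reactants: 3 2,4,6-trihydroxy-3-(3-methylbut-2-en-1-yl)benzaldehyde
Product: 4 2-hydroxy-4,6-bis(methoxymethoxy)-3-(3-methylbut-2-en-1-yl)benzaldehyde
Conditions: MOMCl (2.2 equiv), iPr2NEt (2.5 equiv), CH2Cl2, 0 °C → rt
Reagents that add atoms: chloromethyl methyl ether (MOMCl), COCCl
Why: Williamson-type MOM ether formation is expected at the 4-OH (para to the formyl group, most acidic) and at the less hindered 6-OH, whereas the 2-OH, hydrogen-bonded to the aldehyde and buttressed by the prenyl group, should stay free, the same selectivity that is relied on in the bis-MOM protection of C-prenylated trihydroxyacetophenones.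

Step 3
Reactants: 4 2-hydroxy-4,6-bis(methoxymethoxy)-3-(3-methylbut-2-en-1-yl)benzaldehyde
Product: 5 2-formyl-3,5-bis(methoxymethoxy)-6-(3-methylbut-2-en-1-yl)phenyl trifluoromethanesulfonate
Conditions: Tf2O (1.2 equiv), pyridine (3 equiv), CH2Cl2, –20 → 0 °C
Reagents that add atoms: trifluoromethanesulfonic anhydride (Tf2O), O=S(=O)(OS(=O)(=O)C(F)(F)F)C(F)(F)F
Why: O-Sulfonylation of the chelated phenol with Tf2O and pyridine turns the future C8a oxygen into the triflate leaving group, while the MOM ethers and the prenyl alkene are inert to the buffered reagent at low temperature.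

Step 4
Reactants: 6 1-(3-bromo-4-methoxyphenyl)ethan-1-one; 7 4-bromo-2-methylbut-1-ene
Product: 9 1-[4-methoxy-3-(3-methylbut-3-en-1-yl)phenyl]ethan-1-one, via (3-methylbut-3-en-1-yl)zinc bromide 8 (not isolated)
Conditions: 7, Zn dust (activated), LiCl, THF, 40 °C; then 6, Pd(OAc)2 (2 mol%), 2-dicyclohexylphosphino-2',6'-dimethoxybiphenyl (SPhos, 4 mol%), THF, rt → 50 °C
Reagents that add atoms: none
Why: Negishi coupling in which LiCl-assisted zinc insertion into the primary homoallylic bromide gives an alkylzinc bromide that tolerates the methyl ketone, and with the bulky biaryl phosphine the sp3–sp2 coupling at the aryl bromide should outpace β-hydride elimination.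

Step 5
Reactants: 9 1-[4-methoxy-3-(3-methylbut-3-en-1-yl)phenyl]ethan-1-one; 5 2-formyl-3,5-bis(methoxymethoxy)-6-(3-methylbut-2-en-1-yl)phenyl trifluoromethanesulfonate
Product: 11 2-{1-hydroxy-3-[4-methoxy-3-(3-methylbut-3-en-1-yl)phenyl]-3-oxopropyl}-3,5-bis(methoxymethoxy)-6-(3-methylbut-2-en-1-yl)phenyl trifluoromethanesulfonate (racemic), via the lithium enolate of the ring B ketone 10 (not isolated)
Conditions: 9, LiN(iPr)2 (1.05 equiv), THF, –78 °C; then 5, –78 °C; AcOH in THF, –78 °C
Reagents that add atoms: none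
Why: Directed aldol addition of the preformed lithium enolate of the methyl ketone to the non-enolisable aldehyde at –78 °C, quenched cold to avoid retro-aldol cleavage and dehydration, forms C3–C4 and creates the C4 carbinol centre without control (racemic), which is harmless because that centre is later oxidised.

Step 6
Reactants: 11 2-{1-hydroxy-3-[4-methoxy-3-(3-methylbut-3-en-1-yl)phenyl]-3-oxopropyl}-3,5-bis(methoxymethoxy)-6-(3-methylbut-2-en-1-yl)phenyl trifluoromethanesulfonate (racemic)
Product: 12 2-{1-[(tert-butyldimethylsilyl)oxy]-3-[4-methoxy-3-(3-methylbut-3-en-1-yl)phenyl]-3-oxopropyl}-3,5-bis(methoxymethoxy)-6-(3-methylbut-2-en-1-yl)phenyl trifluoromethanesulfonate (racemic)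
Conditions: TBSOTf (1.3 equiv), 2,6-lutidine (2.5 equiv), CH2Cl2, –78 → –20 °C
Reagents that add atoms: tert-butyldimethylsilyl trifluoromethanesulfonate (TBSOTf), CC(C)(C)[Si](C)(C)OS(=O)(=O)C(F)(F)F
Why: Silyl ether formation with TBSOTf and 2,6-lutidine reaches the hindered benzylic hydroxyl at low temperature and blocks the C4 oxygen against elimination, palladium binding and oxidation in the following steps, while the cold buffered conditions spare the MOM ethers.

Step 7
Reactants: 12 2-{1-[(tert-butyldimethylsilyl)oxy]-3-[4-methoxy-3-(3-methylbut-3-en-1-yl)phenyl]-3-oxopropyl}-3,5-bis(methoxymethoxy)-6-(3-methylbut-2-en-1-yl)phenyl trifluoromethanesulfonate (racemic)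
Product: 13 2-{(3S)-1-[(tert-butyldimethylsilyl)oxy]-3-hydroxy-3-[4-methoxy-3-(3-methylbut-3-en-1-yl)phenyl]propyl}-3,5-bis(methoxymethoxy)-6-(3-methylbut-2-en-1-yl)phenyl trifluoromethanesulfonate (both configurations at the silyloxy carbon)
Conditions: (R)-2-methyl-CBS-oxazaborolidine [(R)-tetrahydro-1-methyl-3,3-diphenyl-1H,3H-pyrrolo[1,2-c][1,3,2]oxazaborole] (20 mol%), catecholborane (1.8 equiv), toluene, –78 → –30 °C; MeOH quench
Reagents that add atoms: none
Why: Corey–Bakshi–Shibata reduction in which the (R)-oxazaborolidine binds the aryl ketone with ring B as the large group and passes hydride from catecholborane to the Re face, setting C2 as (S) by reagent control in both C4 epimers, while catecholborane at low temperature does not hydroborate the two alkenes.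

Step 8
Reactants: 13 2-{(3S)-1-[(tert-butyldimethylsilyl)oxy]-3-hydroxy-3-[4-methoxy-3-(3-methylbut-3-en-1-yl)phenyl]propyl}-3,5-bis(methoxymethoxy)-6-(3-methylbut-2-en-1-yl)phenyl trifluoromethanesulfonate (both configurations at the silyloxy carbon)
Product: 14 (2S)-4-[(tert-butyldimethylsilyl)oxy]-5,7-bis(methoxymethoxy)-2-[4-methoxy-3-(3-methylbut-3-en-1-yl)phenyl]-8-(3-methylbut-2-en-1-yl)chromane (both C4 epimers)
Conditions: Pd(OAc)2 (5 mol%), 2-(di-tert-butylphosphino)-1,1'-binaphthyl (7.5 mol%), Cs2CO3 (1.5 equiv, dried), degassed toluene, 80 °C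
Reagents that add atoms: none
Why: Pd(OAc)2 is reduced by the phosphine to zerovalent palladium, which inserts into the C8a–O bond of the triflate; carbonate-assisted exchange of triflate for the C2 alkoxide gives a seven-membered aryl(alkoxo) chelate of divalent palladium, and C–O reductive elimination forms O1–C8a and returns zerovalent palladium. The closest known reaction type is the Buchwald–Hartwig-type intramolecular etherification of ortho-(3-hydroxyalkyl)aryl halides and sulfonates with secondary alcohols, which gives chromans including 2-arylchromans. Ring C closes in a six-membered mode (formally a 6-exo attack of the alkoxide oxygen on C8a) by contraction of that seven-membered palladacycle. No stereocentre is created: the C2–O bond is not touched, so the (S)-configuration from step 7 is retained, and both C4 epimers cyclise. The step needs reductive elimination to be faster than β-hydride elimination from the C2 alkoxide and than S–O cleavage of the triflate; the bulky electron-rich di-tert-butyl biaryl phosphine, the short tether, dry Cs2CO3 in toluene, the silyl cap on the C4 oxygen (only one hydroxyl can bind palladium) and the meta placement of both MOM-oxy groups relative to C8a are what should secure this.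

Step 9
Reactants: 14 (2S)-4-[(tert-butyldimethylsilyl)oxy]-5,7-bis(methoxymethoxy)-2-[4-methoxy-3-(3-methylbut-3-en-1-yl)phenyl]-8-(3-methylbut-2-en-1-yl)chromane (both C4 epimers)
Product: 15 (2S)-5,7-bis(methoxymethoxy)-2-[4-methoxy-3-(3-methylbut-3-en-1-yl)phenyl]-8-(3-methylbut-2-en-1-yl)chroman-4-ol (both C4 epimers)
Conditions: Bu4NF (TBAF, 1.2 equiv), THF, 0 °C → rt
Reagents that add atoms: none
Why: Fluoride-induced Si–O cleavage frees the C4 hydroxyl while the aryl MOM ethers, the chroman ether and both alkenes are inert, and it is placed before the oxidation because a flavanone would be exposed to ring opening by basic fluoride.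

Step 10
Reactants: 15 (2S)-5,7-bis(methoxymethoxy)-2-[4-methoxy-3-(3-methylbut-3-en-1-yl)phenyl]-8-(3-methylbut-2-en-1-yl)chroman-4-ol (both C4 epimers)
Product: 16 (2S)-5,7-bis(methoxymethoxy)-2-[4-methoxy-3-(3-methylbut-3-en-1-yl)phenyl]-8-(3-methylbut-2-en-1-yl)chroman-4-one
Conditions: Dess–Martin periodinane (1.3 equiv), NaHCO3, CH2Cl2, 0 °C → rt
Reagents that add atoms: none
Why: Dess–Martin oxidation of the secondary benzylic alcohol to the aryl ketone under buffered non-basic conditions merges both C4 epimers into one flavanone, leaves the alkenes alone and gives no opening for base-induced ring cleavage at C2.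

Step 11
Reactants: 16 (2S)-5,7-bis(methoxymethoxy)-2-[4-methoxy-3-(3-methylbut-3-en-1-yl)phenyl]-8-(3-methylbut-2-en-1-yl)chroman-4-one
Product: 17 (2S)-5,7-dihydroxy-2-[4-methoxy-3-(3-methylbut-3-en-1-yl)phenyl]-8-(3-methylbut-2-en-1-yl)chroman-4-one (CNP0286775.1)
Conditions: 3 M aq. HCl/MeOH (1:5), 40 °C
Reagents that add atoms: none
Why: Acid-catalysed transacetalisation (methanolysis) of the two aryl MOM ethers with dilute HCl in methanol, the usual end game for prenylated flavanones, should free the 5- and 7-hydroxyls under conditions mild enough to keep the prenyl group, the 1,1-disubstituted alkene and the C2 configuration.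

Compound list
1 | 2,4,6-trihydroxybenzaldehyde | O=Cc1c(O)cc(O)cc1O | starting material
2 | prenyl bromide (1-bromo-3-methylbut-2-ene) | CC(C)=CCBr | starting material
3 | 2,4,6-trihydroxy-3-(3-methylbut-2-en-1-yl)benzaldehyde | O=Cc1c(O)cc(O)c(CC=C(C)C)c1O | intermediate
4 | 2-hydroxy-4,6-bis(methoxymethoxy)-3-(3-methylbut-2-en-1-yl)benzaldehyde | O=Cc1c(OCOC)cc(OCOC)c(CC=C(C)C)c1O | intermediate
5 | 2-formyl-3,5-bis(methoxymethoxy)-6-(3-methylbut-2-en-1-yl)phenyl trifluoromethanesulfonate | O=Cc1c(OCOC)cc(OCOC)c(CC=C(C)C)c1OS(=O)(=O)C(F)(F)F | intermediate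
6 | 1-(3-bromo-4-methoxyphenyl)ethan-1-one | CC(=O)c1ccc(OC)c(Br)c1 | starting material
7 | 4-bromo-2-methylbut-1-ene | C=C(C)CCBr | starting material
8 | (3-methylbut-3-en-1-yl)zinc bromide | C=C(C)CC[Zn]Br | intermediate (not isolated)
9 | 1-[4-methoxy-3-(3-methylbut-3-en-1-yl)phenyl]ethan-1-one | CC(=O)c1ccc(OC)c(CCC(C)=C)c1 | intermediate
10 | lithium 1-[4-methoxy-3-(3-methylbut-3-en-1-yl)phenyl]ethen-1-olate | [Li+].[O-]C(=C)c1ccc(OC)c(CCC(C)=C)c1 | intermediate (not isolated)
11 | 2-{1-hydroxy-3-[4-methoxy-3-(3-methylbut-3-en-1-yl)phenyl]-3-oxopropyl}-3,5-bis(methoxymethoxy)-6-(3-methylbut-2-en-1-yl)phenyl trifluoromethanesulfonate (racemic) | O=C(CC(O)c1c(OCOC)cc(OCOC)c(CC=C(C)C)c1OS(=O)(=O)C(F)(F)F)c1ccc(OC)c(CCC(C)=C)c1 | intermediate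
12 | 2-{1-[(tert-butyldimethylsilyl)oxy]-3-[4-methoxy-3-(3-methylbut-3-en-1-yl)phenyl]-3-oxopropyl}-3,5-bis(methoxymethoxy)-6-(3-methylbut-2-en-1-yl)phenyl trifluoromethanesulfonate (racemic) | O=C(CC(O[Si](C)(C)C(C)(C)C)c1c(OCOC)cc(OCOC)c(CC=C(C)C)c1OS(=O)(=O)C(F)(F)F)c1ccc(OC)c(CCC(C)=C)c1 | intermediate
13 | 2-{(3S)-1-[(tert-butyldimethylsilyl)oxy]-3-hydroxy-3-[4-methoxy-3-(3-methylbut-3-en-1-yl)phenyl]propyl}-3,5-bis(methoxymethoxy)-6-(3-methylbut-2-en-1-yl)phenyl trifluoromethanesulfonate (both configurations at the silyloxy carbon) | O[C@@H](CC(O[Si](C)(C)C(C)(C)C)c1c(OCOC)cc(OCOC)c(CC=C(C)C)c1OS(=O)(=O)C(F)(F)F)c1ccc(OC)c(CCC(C)=C)c1 | intermediate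
14 | (2S)-4-[(tert-butyldimethylsilyl)oxy]-5,7-bis(methoxymethoxy)-2-[4-methoxy-3-(3-methylbut-3-en-1-yl)phenyl]-8-(3-methylbut-2-en-1-yl)chromane (both C4 epimers) | CC(C)(C)[Si](C)(C)OC1C[C@@H](c3ccc(OC)c(CCC(C)=C)c3)Oc2c(CC=C(C)C)c(OCOC)cc(OCOC)c12 | intermediate
15 | (2S)-5,7-bis(methoxymethoxy)-2-[4-methoxy-3-(3-methylbut-3-en-1-yl)phenyl]-8-(3-methylbut-2-en-1-yl)chroman-4-ol (both C4 epimers) | OC1C[C@@H](c3ccc(OC)c(CCC(C)=C)c3)Oc2c(CC=C(C)C)c(OCOC)cc(OCOC)c12 | intermediate
16 | (2S)-5,7-bis(methoxymethoxy)-2-[4-methoxy-3-(3-methylbut-3-en-1-yl)phenyl]-8-(3-methylbut-2-en-1-yl)chroman-4-one | O=C1C[C@@H](c3ccc(OC)c(CCC(C)=C)c3)Oc2c(CC=C(C)C)c(OCOC)cc(OCOC)c12 | intermediate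
17 | (2S)-5,7-dihydroxy-2-[4-methoxy-3-(3-methylbut-3-en-1-yl)phenyl]-8-(3-methylbut-2-en-1-yl)chroman-4-one (CNP0286775.1) | C=C(C)CCc1cc([C@@H]2CC(=O)c3c(O)cc(O)c(CC=C(C)C)c3O2)ccc1OC | target

Total step count: 11.
Longest linear sequence: 10 steps (steps 1 to 3 and 5 to 11, from 2,4,6-trihydroxybenzaldehyde).

Steps most likely to fail

Step 8. Insertion of palladium into the doubly ortho-substituted C8a–O bond may be slow. Then β-hydride elimination from the palladium alkoxide (oxidation at C2 with reductive loss of the triflate), base-induced S–O cleavage of the triflate, or migration of the silyl group from the C4 to the C2 oxygen could take over. The fallback closes ring C from the other side, with inversion at C2 and without base. It sets out from ketone 12: reduction with the (S)-oxazaborolidine and catecholborane under the conditions of step 7 should give the (3R)-carbinol triflate F1. Et4NOH in dioxane at room temperature then cleaves the S–O bond of the triflate to give the (3R)-hydroxy phenol F2. Mitsunobu cyclisation (PPh3, DIAD, toluene, 0 °C) forms O1–C2 with inversion and comes back to the route at 14. Low temperature and a non-polar solvent are chosen to keep the substitution at the para-methoxybenzylic carbon bimolecular.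

Step 5. The triflyl group may transfer from the aryl oxygen to the neighbouring lithium alkoxide, or the lithium aldolate may undergo retro-aldol cleavage or β-elimination before the quench. The fallback is a Mukaiyama-type addition in which no free alkoxide persists. It sets out from 9, which with TMSOTf and Et3N (CH2Cl2, 0 °C) should give the trimethylsilyl enol ether F3. LiOAc-catalysed (Lewis-base) addition of this enol silane to aldehyde 5 in DMF at –45 °C should give the O-trimethylsilyl aldol adduct F4. Brief treatment with citric acid in methanol at 0 °C comes back to the route at 11.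

Step 11. Acid may promote cyclisation of the C8 prenyl group onto the freed C7 hydroxyl, Markovnikov addition of methanol or HCl across the 1,1-disubstituted alkene, or opening of ring C with erosion at C2. The fallback is a non-protic acetal exchange. It sets out from 16: TMSOTf and 2,2'-bipyridyl in MeCN at 0 °C should convert both aryl MOM ethers into aryl silyl ethers, giving the 5,7-bis(trimethylsilyloxy)flavanone F5. Hydrolysis with water at neutral pH comes back to the route at the target 17.

Further compounds
F1 | step 8 | 2-{(3R)-1-[(tert-butyldimethylsilyl)oxy]-3-hydroxy-3-[4-methoxy-3-(3-methylbut-3-en-1-yl)phenyl]propyl}-3,5-bis(methoxymethoxy)-6-(3-methylbut-2-en-1-yl)phenyl trifluoromethanesulfonate | O[C@H](CC(O[Si](C)(C)C(C)(C)C)c1c(OCOC)cc(OCOC)c(CC=C(C)C)c1OS(=O)(=O)C(F)(F)F)c1ccc(OC)c(CCC(C)=C)c1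
F2 | step 8 | 2-{(3R)-1-[(tert-butyldimethylsilyl)oxy]-3-hydroxy-3-[4-methoxy-3-(3-methylbut-3-en-1-yl)phenyl]propyl}-3,5-bis(methoxymethoxy)-6-(3-methylbut-2-en-1-yl)phenol | O[C@H](CC(O[Si](C)(C)C(C)(C)C)c1c(OCOC)cc(OCOC)c(CC=C(C)C)c1O)c1ccc(OC)c(CCC(C)=C)c1
F3 | step 5 | {1-[4-methoxy-3-(3-methylbut-3-en-1-yl)phenyl]ethenyl}oxy(trimethyl)silane | C=C(O[Si](C)(C)C)c1ccc(OC)c(CCC(C)=C)c1
F4 | step 5 | 2-{3-[4-methoxy-3-(3-methylbut-3-en-1-yl)phenyl]-3-oxo-1-[(trimethylsilyl)oxy]propyl}-3,5-bis(methoxymethoxy)-6-(3-methylbut-2-en-1-yl)phenyl trifluoromethanesulfonate (racemic) | O=C(CC(O[Si](C)(C)C)c1c(OCOC)cc(OCOC)c(CC=C(C)C)c1OS(=O)(=O)C(F)(F)F)c1ccc(OC)c(CCC(C)=C)c1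
F5 | step 11 | (2S)-2-[4-methoxy-3-(3-methylbut-3-en-1-yl)phenyl]-8-(3-methylbut-2-en-1-yl)-5,7-bis[(trimethylsilyl)oxy]chroman-4-one | O=C1C[C@@H](c3ccc(OC)c(CCC(C)=C)c3)Oc2c(CC=C(C)C)c(O[Si](C)(C)C)cc(O[Si](C)(C)C)c12
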